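Both earlier flasks stop with a leftover of first end groups: at the last readings ochre keeps 37.6% of its charge and grey 54.3%.

| flask | first end groups | second end groups | remark | time |
|---|---|---|---|---|
| ochre | 0.014 M | 10 mM | run made earlier |  |
| grey | 0.020 M | 10 mM | run made earlier |  |
| north-west | 0.010 M | 10.0 mM |  | 10 d |
| south | 0.015 M | 10.0 mM |  | 10 d |

- ochre (time / d: links / %, first end groups / %): 1.04: 62.4, 38.8; 2.08: 62.7, 37.3; 3.00: 62.9, 36.7; 4.00: 62.5, 36.9; 5.00: 62.4, 37.6
- grey (time / d: links / %, first end groups / %): 0.417: 43.9, 56.5; 0.833: 45.3, 54.3; 1.25: 46.4, 53.6; 2.50: 46.1, 53.7; 5.00: 46.3, 54.3

(readings scatter by 0.3 percentage points)

- each molecule carries two end groups: a chain counts once for every two ends that are left, dead ends included; the units are half of the end groups of the two monomers charged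

1. which of the two ends with the longer chains by the average number of monomer units in a chain (unreacted monomers counted as chains of one) ("neither" if they lie within 10%) (north-west / south / neither)
2. average number of monomer units in a chain (unreacted monomers counted as chains of one) at the end, north-west
3. average number of monomer units in a chain (unreacted monomers counted as chains of one) at the end, south

Chain length is all ends charged over all ends left, so the fraction left is what needs reckoning. In ochre, time can be off by days: that run reads 62.7% links at 2.08 d and 62.4% at 5.00 d. The scatter of 0.3 percentage points counts through one small difference, second-end charge minus links. That difference is the sensitive number: in balanced north-west each second end that never links leaves one first end over, and the length follows that waste inversely.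

The reckoning here supposes that second ends are lost by a path of their own, so that the share linking is first ends over first ends plus a constant, as on a Michaelis curve. Summed over a run, with no free second ends supposed on the plateaus, waste (second-end charge minus links) is that constant times the logarithm of charged over left. On its plateau ochre reads 8.76 mM of links, giving 1.26 mM; grey reads 9.25 mM, giving 1.20 mM. Their mean, 1.23 mM, is the reading taken for the waste constant, the level of first end groups at which second ends are lost as fast as they link. From a first try of 2.12 mM, it leaves 1.99 mM of first end groups in north-west, length 5.04, and 6.11 mM in south, length 3.46.

The forecast, holding that the flasks “should reach equilibrium”, names north-west and gives 4.4 and 3.46; its north-west lies below the reckoning here.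

The flask gives 5.10 for north-west and 3.48 for south, so north-west ends with the longer chains.

    first end groups + second end groups ⇌ links + released group (K = 2.20, k = 0.0380 L mol⁻¹ s⁻¹)
    released group → by-product carried off (k = 4.70 × 10⁻⁵ s⁻¹)
    second end groups → decomposed reagent (k = 9.50 × 10⁻⁶ s⁻¹)

In north-west the half-life of second end groups by decomposition, 0.84 d at 0.0223 d, is 4.94 times the 0.17 d half-life of released group by carrying-off alone. North-west ends with 0.00804 M of by-product carried off against 0.00196 M of decomposed reagent, and its second end groups, the limiting reagent, stand at 0%. For the neighbour of north-west charged with 0.0025 M of second end groups, the waste constant gives 2.20 mM of links and a length of 1.54; that flask ends at 1.61.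

All runs stem from a simulated flask with constants of no real substance.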